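All runs were computed for an exercise; the scatter is artificial.

**Late gap.** Late in Sunday's run, at 4.00 h, target and substrate together account for 64.8% of the substrate charged, so substrate leaves by another road besides the one to target. The question, though, sits at the other end of a run.

| setting | Tuesday's | Sunday's | flask |
|---|---|---|---|
| substrate | 1.9 M | 1.9 M | 1.9 M |
| coupling partner | 0.95 equiv | 0.95 equiv | 0.950 equiv |
| free catalyst | 2.8 mol% | 4.4 mol% | 2 mol% |
| remark | run made earlier | run made earlier |  |

| run | time / h | target / % | substrate / % |
|---|---|---|---|
| Tuesday's | 0.200 | 1.9 | 89.0 |
| Tuesday's | 0.667 | 8.9 | 69.6 |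
| Tuesday's | 1.00 | 12.5 | 60.7 |
| Tuesday's | 1.50 | 19.3 | 48.3 |
| Tuesday's | 2.50 | 28.1 | 32.7 |
| Tuesday's | 3.00 | 32.4 | 26.5 |
| Tuesday's | 4.00 | 38.5 | 18.5 |
| Sunday's | 0.500 | 10.5 | 71.3 |
| Sunday's | 1.00 | 19.9 | 53.7 |
| Sunday's | 1.50 | 27.8 | 41.4 |
| Sunday's | 2.50 | 41.1 | 24.1 |
| Sunday's | 3.00 | 45.6 | 18.5 |
| Sunday's | 4.00 | 53.0 | 11.8 |

(each reading ± 0.5 percentage points)

* apparent order in free catalyst when 5.0% of the substrate are converted (percent change of the rate of making target for one percent more free catalyst charged)
* apparent order in coupling partner when 5.0% of the substrate are converted (percent change of the rate of making target for one percent more coupling partner charged)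

- no earlier run changes the charge of coupling partner; that part of a forecast is a guess

**Two times.** I compare two times. The first is the lag: Tuesday's first two target readings, drawn back to zero target, give 0.0732 h, a reading that carries their scatter. The second is the mark time, when the flask reaches 5.0% conversion. The first substrate readings give a loss constant of 0.583 /h on Tuesday and 0.677 /h on Sunday. A straight line to the flask's loading gives 0.536 /h, so the mark time is 0.0957 h. Their ratio is 0.765: this is the fill ratio, lag over mark time.

**My reckoning.** At that ratio I place the mark inside the pre-steady-state build-up, with the target rate still climbing in time. I take that rate as proportional to catalyst, but more catalyst also brings the mark sooner, by the catalyst-dependent share of the loss, 21.9% in the flask. So I expect an order in catalyst of 0.781. No run varies the partner, so I give it no number.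

**The forecast.** It gives 1.05 (0.7 to 1.45) in catalyst and 0.8 (0.3 to 1.1) in partner, holding that “its formation or capture may limit the rate somewhat”.

**The result.** The flask gives 0.68 in catalyst and 0.014 in partner, each under the forecast's low end.

    substrate + free catalyst → catalyst intermediate A (k = 6.84 /M/h)
    catalyst intermediate A → catalyst intermediate B (k = 29.8 /h)
    coupling partner + catalyst intermediate B → catalyst intermediate C (k = 503 /M/h)
    catalyst intermediate C → catalyst intermediate D (k = 25.9 /h)
    catalyst intermediate D → released group + catalyst intermediate E (k = 2350 /h)
    catalyst intermediate E → free catalyst + target (k = 30.4 /h)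
    2 substrate → homo dimer (k = 0.114 /M/h)

At 0.400 h the flask holds 0.572% of its catalyst as catalyst intermediate B, the form that meets the partner, and 19.3% as catalyst intermediate C. Tuesday's lag of 0.0732 h is 0.836 of the 0.0876 h the flask takes to reach the mark.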